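Ring B is a cyclohexene whose C5–C10 bond is also the fusion bond of ring A, so a retro-Diels–Alder cut through C5–C10 and C6–C7 unravels both rings into one achiral chain: an (E)-enal dienophile (C5=C6, the formyl group a removable catalyst handle) linked by C4–C1 to a 2-silyloxy diene (C7=C8–C9=C10) that already bears the homofarnesyl chain on C9. One catalytic enantioselective intramolecular Diels–Alder reaction closes the trans-decalin and sets C5 and C10; the C8 enol ether it leaves then supplies the C8 ketone, through which C9 is equilibrated and the C7=C8 methyl alkene is installed.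

Key step: step 10

Remark on the chemistry: decalin carbons are numbered as in drimanes (ring A = C1–C5 and C10, ring B = C5–C10, gem-dimethyl on C4, angular methyl on C10, side chain on C9); "homofarnesyl" = (3E,7E)-4,8,12-trimethyltrideca-3,7,11-trien-1-yl. The enantiomer of the boron catalyst that gives the drawn configuration is used in step 10.

Step 1
Reactants: 1 (2E,6E)-farnesyl bromide
Product: 3 (3E,7E)-homofarnesol, via homofarnesyl(isopropoxy)dimethylsilane 2 (not isolated)
Conditions: ClCH2SiMe2(Oi-Pr), Mg, THF (Grignard reagent formed first); then 1, Li2CuCl4 (3 mol%), THF, −20 to 0 °C; then KF, KHCO3, 30% H2O2, THF/MeOH, rt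
Reagents that add atoms: (chloromethyl)(isopropoxy)dimethylsilane, used as its Grignard reagent, CC(C)O[Si](C)(C)CCl; hydrogen peroxide, OO
Why: Copper-catalysed SN2 cross-coupling of the silylmethyl Grignard reagent with the primary allylic bromide should keep the 2E geometry, and Tamao–Fleming oxidation then replaces silicon by hydroxyl without touching the trisubstituted alkenes (one-carbon homologation).

Step 2
Reactants: 3 (3E,7E)-homofarnesol
Product: 4 (3E,7E)-homofarnesyl iodide
Conditions: I2, PPh3, imidazole, CH2Cl2, 0 °C to rt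
Reagents that add atoms: iodine, II
Why: Appel-type iodination of a primary alcohol proceeds under buffered, non-acidic conditions that should leave the triene intact.

Step 3
Reactants: 5 acetylacetone; 4 (3E,7E)-homofarnesyl iodide
Product: 6 3-homofarnesylpentane-2,4-dione
Conditions: K2CO3, acetone, reflux (excess 5)
Reagents that add atoms: none
Why: C-alkylation of the soft potassium acetylacetonate with a primary iodide (acetoacetic-type alkylation) should dominate, and excess dione suppresses dialkylation.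

Step 4
Reactants: 6 3-homofarnesylpentane-2,4-dione
Product: 7 (2E)-4-oxo-3-homofarnesylpent-2-en-2-yl triflate (triflate trans to acetyl)
Conditions: Tf2O, aqueous Me4NOH, hexanes/toluene, 5 °C
Reagents that add atoms: triflic anhydride, O=S(=O)(OS(=O)(=O)C(F)(F)F)C(F)(F)F
Why: O-sulfonylation of the non-chelated tetraalkylammonium enolate should occur on the oxygen anti to the remaining acetyl group, giving the E vinylogous acyl triflate (methyl cis to acetyl); the geometric isomers are separable and assignable by NOE.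

Step 5
Reactants: 8 2,2-dimethylpent-4-enal
Product: 9 ethyl (2E)-4,4-dimethylhepta-2,6-dienoate
Conditions: (EtO)2P(O)CH2CO2Et, NaH, THF, 0 °C to rt
Reagents that add atoms: triethyl phosphonoacetate, CCOC(=O)CP(=O)(OCC)OCC
Why: Horner–Wadsworth–Emmons olefination of a non-enolisable α-quaternary aldehyde should give the E enoate.

Step 6
Reactants: 9 ethyl (2E)-4,4-dimethylhepta-2,6-dienoate
Product: 10 (2E)-4,4-dimethylhepta-2,6-dien-1-ol
Conditions: i-Bu2AlH (2.2 equiv), CH2Cl2, −78 to 0 °C
Reagents that add atoms: none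
Why: 1,2-Reduction of the enoate by the aluminium hydride gives the allylic alcohol without touching either alkene.

Step 7
Reactants: 10 (2E)-4,4-dimethylhepta-2,6-dien-1-ol; 7 (2E)-4-oxo-3-homofarnesylpent-2-en-2-yl triflate
Product: 12 (3E,9E)-11-hydroxy-4,8,8-trimethyl-3-homofarnesylundeca-3,9-dien-2-one, via bis(9-BBN) adduct 11 (not isolated)
Conditions: 9-BBN (2.1 equiv), THF, 0 °C to rt; then 7, Pd(dppf)Cl2 (5 mol%), AsPh3, Cs2CO3, DMF/THF/H2O, rt
Reagents that add atoms: none
Why: 9-BBN hydroborates only the unhindered terminal alkene (anti-Markovnikov), and the B-alkyl Suzuki–Miyaura coupling with the activated vinyl triflate proceeds with retention of geometry, placing the tether trans to the acetyl group.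

Step 8
Reactants: 12 (3E,9E)-11-hydroxy-4,8,8-trimethyl-3-homofarnesylundeca-3,9-dien-2-one
Product: 13 (2E,8E)-4,4,8-trimethyl-10-oxo-9-homofarnesylundeca-2,8-dienal
Conditions: MnO2 (activated, excess), CH2Cl2, rt
Reagents that add atoms: none
Why: MnO2 oxidises the allylic alcohol selectively to the (E)-enal and leaves the enone and the isolated alkenes alone.

Step 9
Reactants: 13 (2E,8E)-4,4,8-trimethyl-10-oxo-9-homofarnesylundeca-2,8-dienal
Product: 14 (2E,8E)-4,4,8-trimethyl-9-homofarnesyl-10-(triisopropylsilyloxy)undeca-2,8,10-trienal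
Conditions: TIPSOTf, Et3N, CH2Cl2, −78 to 0 °C
Reagents that add atoms: triisopropylsilyl triflate, CC(C)[Si](OS(=O)(=O)C(F)(F)F)(C(C)C)C(C)C
Why: Soft enolisation of the methyl ketone at its α′-methyl group gives the cross-conjugated 2-silyloxy diene, while the enal has no enolisable hydrogen (C4 is quaternary) and should stay untouched.

Step 10
Reactants: 14 (2E,8E)-4,4,8-trimethyl-9-homofarnesyl-10-(triisopropylsilyloxy)undeca-2,8,10-trienal
Product: 15 (5S,6S,10S)-6α-formyl-9-homofarnesyl-4,4,10-trimethyl-8-(triisopropylsilyloxy)-trans-octal-8-ene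
Conditions: 3,3-diphenyl-1-(o-tolyl)tetrahydropyrrolo[1,2-c][1,3,2]oxazaborole·HNTf2 (20 mol%, using the enantiomer that gives (5S,6S,10S)-15), CH2Cl2, −78 to −20 °C
Reagents that add atoms: none
Why: The boron Lewis acid binds the formyl oxygen of the s-trans enal and lowers its LUMO, and the 2-silyloxy diene (s-cis form favoured by its 2,3-disubstitution) adds across C5=C6 in a concerted, asynchronous type 1 intramolecular Diels–Alder reaction that forms C5–C10 and C6–C7 together. The closest known reaction type is the chiral-oxazaborolidinium-catalysed intramolecular Diels–Alder reaction of (E)-2,8,10-trienals to trans-fused octalins. Ring B is closed by the [4+2] cycloaddition itself and ring A by the same event through the four-carbon tether C1–C4 in the fused mode with a chair-like tether. The trans C5–H/C10–CH3 relationship should follow from the endo-formyl transition state of the (E)-enal (tether exo at C5) combined with the (E)-C9=C10 geometry that holds the methyl group inside and the tether outside; C6 is set by suprafacial addition and is erased in step 11. The absolute configuration (5S,10S) is set by the catalyst, whose aryl groups should screen the Re face of C5 so that C10 bonds to its Si face. The step needs endo (trans-fusion) and facial selectivity, secured by the Lewis-acid-enhanced endo preference, by the C4 gem-dimethyl group that disfavours an endo tether, and by the catalyst, while the regiochemistry is fixed by the tether.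

Step 11
Reactants: 15 (5S,6S,10S)-6α-formyl-9-homofarnesyl-4,4,10-trimethyl-8-(triisopropylsilyloxy)-trans-octal-8-ene
Product: 16 (5S,10S)-9-homofarnesyl-4,4,10-trimethyl-8-(triisopropylsilyloxy)-trans-octal-8-ene
Conditions: RhCl3·3H2O (5 mol%), dppp (10 mol%), diglyme, 160 °C, N2 sweep
Reagents that add atoms: none
Why: Tsuji–Wilkinson-type decarbonylation (formyl C–H oxidative addition, CO extrusion, reductive elimination) replaces the handle on C6 by hydrogen, and the silyl enol ether and trisubstituted alkenes should be tolerated.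

Step 12
Reactants: 16 (5S,10S)-9-homofarnesyl-4,4,10-trimethyl-8-(triisopropylsilyloxy)-trans-octal-8-ene
Product: 17 (5S,9R,10S)-9-homofarnesyl-4,4,10-trimethyl-trans-decalin-8-one
Conditions: Bu4NF, AcOH, THF, 0 °C to rt; then K2CO3, MeOH, rt
Reagents that add atoms: none
Why: Fluoride cleaves the silyl enol ether and protonation at C9 anti to the angular methyl group should give the 9β (equatorial) side chain, which is also the thermodynamically preferred epimer that the base treatment secures.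

Step 13
Reactants: 17 (5S,9R,10S)-9-homofarnesyl-4,4,10-trimethyl-trans-decalin-8-one
Product: 19 (5S,9R,10S)-9-homofarnesyl-4,4,10-trimethyl-trans-octal-7-en-8-yl triflate, via lithium C7-enolate 18 (not isolated)
Conditions: LiN(i-Pr)2, THF, −78 °C; then PhNTf2, −78 to 0 °C
Reagents that add atoms: N-phenylbis(trifluoromethanesulfonimide), O=S(=O)(N(c1ccccc1)S(=O)(=O)C(F)(F)F)C(F)(F)F
Why: Kinetic deprotonation should occur at the C7 methylene (the C9 methine is shielded by the quaternary C10 and the chain), so O-triflation fixes the Δ7 enol triflate without epimerising C9.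

Step 14
Reactants: 19 (5S,9R,10S)-9-homofarnesyl-4,4,10-trimethyl-trans-octal-7-en-8-yl triflate
Product: 20 CNP0141177.1, (5S,9S,10S)-9-homofarnesyl-4,4,8,10-tetramethyl-trans-octal-7-ene
Conditions: MeMgBr, Fe(acac)3 (5 mol%), THF/NMP, −30 to 0 °C
Reagents that add atoms: methylmagnesium bromide, C[Mg]Br
Why: Iron-catalysed Kumada-type cross-coupling of the enol triflate installs the C8 methyl group with retention of the alkene position, and no stereocentre is touched.

Compound list
1 | (2E,6E)-farnesyl bromide [(2E,6E)-1-bromo-3,7,11-trimethyldodeca-2,6,10-triene] | CC(C)=CCC/C(C)=C/CC/C(C)=C/CBr | starting material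
2 | homofarnesyl(isopropoxy)dimethylsilane | CC(C)=CCC/C(C)=C/CC/C(C)=C/CC[Si](C)(C)OC(C)C | intermediate
3 | (3E,7E)-homofarnesol [(3E,7E)-4,8,12-trimethyltrideca-3,7,11-trien-1-ol] | CC(C)=CCC/C(C)=C/CC/C(C)=C/CCO | intermediate
4 | (3E,7E)-homofarnesyl iodide [(6E,10E)-13-iodo-2,6,10-trimethyltrideca-2,6,10-triene] | CC(C)=CCC/C(C)=C/CC/C(C)=C/CCI | intermediate
5 | acetylacetone (pentane-2,4-dione) | CC(=O)CC(C)=O | starting material
6 | 3-homofarnesylpentane-2,4-dione | CC(C)=CCC/C(C)=C/CC/C(C)=C/CCC(C(C)=O)C(C)=O | intermediate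
7 | (2E)-4-oxo-3-homofarnesylpent-2-en-2-yl trifluoromethanesulfonate (triflate trans to acetyl) | CC(C)=CCC/C(C)=C/CC/C(C)=C/CC/C(C(C)=O)=C(/C)OS(=O)(=O)C(F)(F)F | intermediate
8 | 2,2-dimethylpent-4-enal | O=CC(C)(C)CC=C | starting material
9 | ethyl (2E)-4,4-dimethylhepta-2,6-dienoate | CCOC(=O)/C=C/C(C)(C)CC=C | intermediate
10 | (2E)-4,4-dimethylhepta-2,6-dien-1-ol | OC/C=C/C(C)(C)CC=C | intermediate
11 | bis(9-BBN) adduct of 10: 9-[(5E)-4,4-dimethyl-7-(9-borabicyclo[3.3.1]nonan-9-yloxy)hept-5-en-1-yl]-9-borabicyclo[3.3.1]nonane | C1CCC2CCCC1B2CCCC(C)(C)/C=C/COB1C2CCCC1CCC2 | intermediate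
12 | (3E,9E)-11-hydroxy-4,8,8-trimethyl-3-homofarnesylundeca-3,9-dien-2-one | CC(C)=CCC/C(C)=C/CC/C(C)=C/CC/C(C(C)=O)=C(/C)CCCC(C)(C)/C=C/CO | intermediate
13 | (2E,8E)-4,4,8-trimethyl-10-oxo-9-homofarnesylundeca-2,8-dienal | CC(C)=CCC/C(C)=C/CC/C(C)=C/CC/C(C(C)=O)=C(/C)CCCC(C)(C)/C=C/C=O | intermediate
14 | (2E,8E)-4,4,8-trimethyl-9-homofarnesyl-10-(triisopropylsilyloxy)undeca-2,8,10-trienal | CC(C)=CCC/C(C)=C/CC/C(C)=C/CC/C(C(=C)O[Si](C(C)C)(C(C)C)C(C)C)=C(/C)CCCC(C)(C)/C=C/C=O | intermediate
15 | (5S,6S,10S)-6α-formyl-9-homofarnesyl-4,4,10-trimethyl-8-(triisopropylsilyloxy)-trans-octal-8-ene (drimane numbering) | CC(C)=CCC/C(C)=C/CC/C(C)=C/CCC1=C(O[Si](C(C)C)(C(C)C)C(C)C)C[C@H](C=O)[C@H]2C(C)(C)CCC[C@]12C | intermediate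
16 | (5S,10S)-9-homofarnesyl-4,4,10-trimethyl-8-(triisopropylsilyloxy)-trans-octal-8-ene | CC(C)=CCC/C(C)=C/CC/C(C)=C/CCC1=C(O[Si](C(C)C)(C(C)C)C(C)C)CC[C@H]2C(C)(C)CCC[C@]12C | intermediate
17 | (5S,9R,10S)-9-homofarnesyl-4,4,10-trimethyl-trans-decalin-8-one | CC(C)=CCC/C(C)=C/CC/C(C)=C/CC[C@H]1C(=O)CC[C@H]2C(C)(C)CCC[C@]12C | intermediate
18 | lithium C7-enolate of 17 | CC(C)=CCC/C(C)=C/CC/C(C)=C/CC[C@H]1C(O[Li])=CC[C@H]2C(C)(C)CCC[C@]12C | intermediate
19 | (5S,9R,10S)-9-homofarnesyl-4,4,10-trimethyl-trans-octal-7-en-8-yl trifluoromethanesulfonate | CC(C)=CCC/C(C)=C/CC/C(C)=C/CC[C@H]1C(OS(=O)(=O)C(F)(F)F)=CC[C@H]2C(C)(C)CCC[C@]12C | intermediate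
20 | CNP0141177.1, (4aS,5S,8aS)-1,1,4a,6-tetramethyl-5-[(3E,7E)-4,8,12-trimethyltrideca-3,7,11-trien-1-yl]-1,2,3,4,4a,5,8,8a-octahydronaphthalene | CC(C)=CCC/C(C)=C/CC/C(C)=C/CC[C@H]1C(C)=CC[C@H]2C(C)(C)CCC[C@]12C | target

Total step count: 14. Longest linear sequence: 12 steps (steps 1–4, then 7–14).

Steps most likely to fail

Step 10. The cycloaddition joins a tetrasubstituted diene terminus to a neopentyl β-carbon, so it may be sluggish. Facial or endo/exo (ring-fusion) control may erode through a stepwise pathway, and the catalyst may desilylate the diene. Fallback (covalent auxiliary in place of the catalyst), from 13 back to 15: Pinnick oxidation of 13 (NaClO2, NaH2PO4, 2-methyl-2-butene, t-BuOH/H2O) would give (2E,8E)-4,4,8-trimethyl-10-oxo-9-homofarnesylundeca-2,8-dienoic acid F1. Coupling with (S)-4-benzyl-2-oxazolidinone (DCC, DMAP, CH2Cl2) would give the N-enoyl imide (4S)-4-benzyl-3-[(2E,8E)-4,4,8-trimethyl-10-oxo-9-homofarnesylundeca-2,8-dienoyl]oxazolidin-2-one F2. TIPSOTf/Et3N would convert it into the silyl dienol ether imide F3. Me2AlCl (1.4 equiv, CH2Cl2, −30 °C) should then promote the chelation-controlled endo intramolecular Diels–Alder reaction, the benzyl group shielding the Re face of C5, to the (5S,6S,10S)-cycloadduct imide F4. LiBH4 (Et2O, 1 equiv H2O) would release the auxiliary and give the (5S,6S,10S)-6α-hydroxymethyl octalin silyl enol ether F5, and Dess–Martin oxidation would return aldehyde 15.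

Step 4. Geometric control in the O-sulfonylation of the symmetric diketone enolate may be poor, giving the isomer with the triflate cis to acetyl. Fallback (β-keto ester with documented stereocomplementary enol sulfonylation), from 4 back to 12: alkylation of ethyl acetoacetate with 4 (NaH, THF/DMF) would give ethyl 2-homofarnesyl-3-oxobutanoate F6. TsCl, N-methylimidazole and Et3N in MeCN should give the (E)-enol tosylate, ethyl (2E)-2-homofarnesyl-3-(tosyloxy)but-2-enoate F7. B-alkyl Suzuki–Miyaura coupling with borane 11 (Pd(OAc)2, 2-dicyclohexylphosphino-2′,6′-dimethoxybiphenyl, K3PO4, THF/H2O) would give ethyl (2E,8E)-10-hydroxy-3,7,7-trimethyl-2-homofarnesyldeca-2,8-dienoate F8. MeNHOMe·HCl with i-PrMgCl would give the N-methoxy-N-methylamide F9, and MeMgBr would give hydroxy enone 12.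

Step 11. At 160 °C, Rh–H-mediated alkene migration, dehydroformylation to an alkene or loss of the silyl enol ether may compete with decarbonylation. Fallback (radical decarboxylation in place of metal-mediated decarbonylation), from 15 back to 17: Bu4NF/AcOH followed by K2CO3/MeOH would give the (5S,6S,9R,10S)-8-oxo-6α-carbaldehyde F10. Pinnick oxidation would give the keto acid F11. 2-Mercaptopyridine N-oxide and DCC would give the N-acyloxy-2-thiopyridone (Barton ester) F12, and photolysis with t-BuSH (Barton decarboxylation) would deliver ketone 17.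

Further compounds
F1 | step 10 | (2E,8E)-4,4,8-trimethyl-10-oxo-9-homofarnesylundeca-2,8-dienoic acid | CC(C)=CCC/C(C)=C/CC/C(C)=C/CC/C(C(C)=O)=C(/C)CCCC(C)(C)/C=C/C(O)=O
F2 | step 10 | (4S)-4-benzyl-3-[(2E,8E)-4,4,8-trimethyl-10-oxo-9-homofarnesylundeca-2,8-dienoyl]oxazolidin-2-one | CC(C)=CCC/C(C)=C/CC/C(C)=C/CC/C(C(C)=O)=C(/C)CCCC(C)(C)/C=C/C(=O)N1[C@@H](Cc2ccccc2)COC1=O
F3 | step 10 | (4S)-4-benzyl-3-[(2E,8E)-4,4,8-trimethyl-9-homofarnesyl-10-(triisopropylsilyloxy)undeca-2,8,10-trienoyl]oxazolidin-2-one | CC(C)=CCC/C(C)=C/CC/C(C)=C/CC/C(C(=C)O[Si](C(C)C)(C(C)C)C(C)C)=C(/C)CCCC(C)(C)/C=C/C(=O)N1[C@@H](Cc2ccccc2)COC1=O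
F4 | step 10 | (5S,6S,10S)-cycloadduct imide, 6α-[(4S)-4-benzyl-2-oxooxazolidine-3-carbonyl]-9-homofarnesyl-4,4,10-trimethyl-8-(triisopropylsilyloxy)-trans-octal-8-ene | CC(C)=CCC/C(C)=C/CC/C(C)=C/CCC1=C(O[Si](C(C)C)(C(C)C)C(C)C)C[C@H](C(=O)N3[C@@H](Cc4ccccc4)COC3=O)[C@H]2C(C)(C)CCC[C@]12C
F5 | step 10 | (5S,6S,10S)-6α-(hydroxymethyl)-9-homofarnesyl-4,4,10-trimethyl-8-(triisopropylsilyloxy)-trans-octal-8-ene | CC(C)=CCC/C(C)=C/CC/C(C)=C/CCC1=C(O[Si](C(C)C)(C(C)C)C(C)C)C[C@H](CO)[C@H]2C(C)(C)CCC[C@]12C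
F6 | step 4 | ethyl 2-homofarnesyl-3-oxobutanoate | CC(C)=CCC/C(C)=C/CC/C(C)=C/CCC(C(C)=O)C(=O)OCC
F7 | step 4 | ethyl (2E)-2-homofarnesyl-3-(tosyloxy)but-2-enoate | CC(C)=CCC/C(C)=C/CC/C(C)=C/CC/C(C(=O)OCC)=C(/C)OS(=O)(=O)c1ccc(C)cc1
F8 | step 4 | ethyl (2E,8E)-10-hydroxy-3,7,7-trimethyl-2-homofarnesyldeca-2,8-dienoate | CC(C)=CCC/C(C)=C/CC/C(C)=C/CC/C(C(=O)OCC)=C(/C)CCCC(C)(C)/C=C/CO
F9 | step 4 | (2E,8E)-10-hydroxy-N-methoxy-N,3,7,7-tetramethyl-2-homofarnesyldeca-2,8-dienamide | CC(C)=CCC/C(C)=C/CC/C(C)=C/CC/C(C(=O)N(C)OC)=C(/C)CCCC(C)(C)/C=C/CO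
F10 | step 11 | (5S,6S,9R,10S)-9-homofarnesyl-4,4,10-trimethyl-8-oxo-trans-decalin-6α-carbaldehyde | CC(C)=CCC/C(C)=C/CC/C(C)=C/CC[C@H]1C(=O)C[C@H](C=O)[C@H]2C(C)(C)CCC[C@]12C
F11 | step 11 | (5S,6S,9R,10S)-9-homofarnesyl-4,4,10-trimethyl-8-oxo-trans-decalin-6α-carboxylic acid | CC(C)=CCC/C(C)=C/CC/C(C)=C/CC[C@H]1C(=O)C[C@H](C(O)=O)[C@H]2C(C)(C)CCC[C@]12C
F12 | step 11 | 2-thioxopyridin-1(2H)-yl (5S,6S,9R,10S)-9-homofarnesyl-4,4,10-trimethyl-8-oxo-trans-decalin-6α-carboxylate | CC(C)=CCC/C(C)=C/CC/C(C)=C/CC[C@H]1C(=O)C[C@H](C(=O)ON3C=CC=CC3=S)[C@H]2C(C)(C)CCC[C@]12C
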